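The two outer rings are the same 3-butyryl-5-methylphloroglucinol methylated on different oxygens: in ring A the OCH3 sits at C4 beside the C5 butyryl, in ring B at C6 across from the C3 butyryl. Each ring is therefore folded from an acyclic keto ester arm in which that oxygen is already a methyl enol ether. One base treatment forms ring A C5–C6 and ring B C2–C3 by intramolecular Claisen condensation and aromatises both. The precursor is 2,4,6-tris(benzyloxy)butyrophenone with the two arms on C3 and C5. Its arm butyryl ketones are kept as silyl-protected alcohols until the step before, so each bridge-forming alkylation has one nucleophilic site.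

Key step: step 18

Remark: the sp3 centres made in the arms (carbinol carbons, C4 of 17, the two ester α-carbons) are uncontrolled and all vanish by step 18, so 14–31 are carried as stereoisomer mixtures; the arm-B enol ether of 27–30 is expected as a mixture of E/Z and double-bond-position isomers, which the base of step 18 should funnel through one dienolate.

Step 1
Reactants: 1 phloroglucinol; 2 butyryl chloride
Product: 3 1-(2,4,6-trihydroxyphenyl)butan-1-one
Conditions: AlCl3, PhNO2/CH2Cl2, 0 °C → rt; aq. HCl
Reagents that add atoms: none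
Why: Friedel–Crafts C-acylation of the very electron-rich triol should stop after one acyl group because the new ketone deactivates the ring.

Step 2
Reactants: 3 1-(2,4,6-trihydroxyphenyl)butan-1-one
Product: 5 5-butanoyl-2,4,6-trihydroxybenzene-1,3-dicarbaldehyde, via bis(iminium) dichloride 4 (not isolated)
Conditions: POCl3, DMF, EtOAc, 0 °C → rt; then H2O, 50 °C
Reagents that add atoms: N,N-dimethylformamide CN(C)C=O; water O
Why: Vilsmeier–Haack formylation should attack the only two free positions of the still electron-rich acylphloroglucinol, and hydrolysis of the bis(iminium) salt releases the dialdehyde.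

Step 3
Reactants: 5 5-butanoyl-2,4,6-trihydroxybenzene-1,3-dicarbaldehyde
Product: 6 2,4,6-tris(benzyloxy)-5-butanoylbenzene-1,3-dicarbaldehyde
Conditions: BnBr, K2CO3, DMF, 60 °C
Reagents that add atoms: benzyl bromide BrCc1ccccc1
Why: Williamson etherification of the three acidic chelated phenols; C-benzylation is disfavoured because every ring carbon is substituted and attack there would destroy aromaticity.

Step 4
Reactants: 6 2,4,6-tris(benzyloxy)-5-butanoylbenzene-1,3-dicarbaldehyde
Product: 7 1-[2,4,6-tris(benzyloxy)-3,5-bis(hydroxymethyl)phenyl]butan-1-one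
Conditions: NaBH4, THF/MeOH, −10 °C
Reagents that add atoms: none
Why: chemoselective hydride reduction, since NaBH4 should reduce the two aldehydes much faster than the aryl ketone, which is twisted out of plane and shielded by two ortho benzyloxy groups.

Step 5
Reactants: 7 1-[2,4,6-tris(benzyloxy)-3,5-bis(hydroxymethyl)phenyl]butan-1-one
Product: 8 1-[2,4,6-tris(benzyloxy)-3,5-bis(bromomethyl)phenyl]butan-1-one
Conditions: PBr3, pyridine (cat.), CH2Cl2, 0 °C
Reagents that add atoms: phosphorus tribromide BrP(Br)Br
Why: alcohol-to-bromide substitution of activated benzylic alcohols at low temperature, with pyridine buffering HBr so that the benzyl ethers stay; the ring has no free position for self-alkylation, and 8 is used at once.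

Step 6
Reactants: 9 methyl 3-oxopentanoate
Product: 10 methyl (E)-3-methoxypent-2-enoate
Conditions: HC(OMe)3, H2SO4 (cat.), MeOH, rt
Reagents that add atoms: trimethyl orthoformate COC(OC)OC
Why: acid-catalysed enol ether formation of a β-keto ester with an orthoformate should give the conjugated E β-methoxyacrylate, the thermodynamic isomer.

Step 7
Reactants: 11 N-methoxy-N-methylacetamide; 12 butanal
Product: 14 rac-3-hydroxy-N-methoxy-N-methylhexanamide, via lithium amide enolate 13 (not isolated)
Conditions: LiN(iPr)2, THF, −78 °C; then 12; aq. NH4Cl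
Reagents that add atoms: none
Why: aldol addition of the lithium enolate of the N-methoxy-N-methylamide to butanal; the carbinol centre is not controlled and is oxidised away in step 17.

Step 8
Reactants: 14 rac-3-hydroxy-N-methoxy-N-methylhexanamide
Product: 15 rac-3-[(tert-butyldimethylsilyl)oxy]-N-methoxy-N-methylhexanamide
Conditions: TBSCl, imidazole, DMF, rt
Reagents that add atoms: tert-butyldimethylsilyl chloride CC(C)(C)[Si](C)(C)Cl
Why: standard silyl ether formation on a secondary alcohol, which blocks retro-aldol cleavage and masks the future butyryl ketone of arm B.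

Step 9
Reactants: 10 methyl (E)-3-methoxypent-2-enoate; 15 rac-3-[(tert-butyldimethylsilyl)oxy]-N-methoxy-N-methylhexanamide
Product: 17 methyl (E)-7-[(tert-butyldimethylsilyl)oxy]-3-methoxy-4-methyl-5-oxodec-2-enoate (both diastereomers), via lithium dienolate 16 (not isolated)
Conditions: LiN(iPr)2, THF, −78 °C; then 15, −78 → −40 °C; aq. NH4Cl
Reagents that add atoms: none
Why: vinylogous Claisen-type acylation, in which γ-deprotonation gives a 1,3-dioxygenated dienolate that should acylate at its terminal γ-carbon, while the chelated tetrahedral adduct of the N-methoxy-N-methylamide prevents a second addition; C4 is formed without control and becomes sp2 later.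

Step 10
Reactants: 18 methyl 2-methyl-3-oxobutanoate
Product: 19 methyl (E)-3-methoxy-2-methylbut-2-enoate
Conditions: HC(OMe)3, H2SO4 (cat.), MeOH, rt
Reagents that add atoms: trimethyl orthoformate COC(OC)OC
Why: the same orthoformate enol ether formation as in step 6; the double-bond geometry is of no consequence because the dienolate of step 11 erases it.

Step 11
Reactants: 19 methyl (E)-3-methoxy-2-methylbut-2-enoate; 12 butanal
Product: 21 rac-4-methoxy-3-methyl-6-propyl-5,6-dihydro-2H-pyran-2-one, via lithium dienolate 20 (not isolated)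
Conditions: LiN(iPr)2, THF, −78 °C; then 12, −78 → 0 °C; aq. NH4Cl
Reagents that add atoms: none
Why: vinylogous aldol addition of the γ-lithiated β-methoxy enoate to butanal, followed by closure of the alkoxide onto the cis ester, is the established way to 4-methoxy-5,6-dihydropyran-2-ones; the carbinol centre is racemic and is oxidised away later.

Step 12
Reactants: 21 rac-4-methoxy-3-methyl-6-propyl-5,6-dihydro-2H-pyran-2-one
Product: 24 rac-(E)-5-[(tert-butyldimethylsilyl)oxy]-3-methoxy-2-methyloct-2-enoic acid, via lithium hydroxy carboxylate 22 (not isolated), via silyl ester silyl ether 23 (not isolated)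
Conditions: LiOH, THF/H2O, rt; then TBSCl, imidazole, DMF; then K2CO3 (cat.), MeOH/THF/H2O, 0 °C; citric acid to pH 5
Reagents that add atoms: lithium hydroxide [Li+].[OH-]; tert-butyldimethylsilyl chloride CC(C)(C)[Si](C)(C)Cl
Why: saponification opens the lactone, silylation of both oxygens prevents relactonisation, and only the labile silyl ester is then hydrolysed; the ring origin fixes the carboxyl cis to C4, the enol ether geometry that arm A needs in step 18.

Step 13
Reactants: 24 rac-(E)-5-[(tert-butyldimethylsilyl)oxy]-3-methoxy-2-methyloct-2-enoic acid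
Product: 26 rac-methyl (E)-7-[(tert-butyldimethylsilyl)oxy]-5-methoxy-4-methyl-3-oxodec-4-enoate, via acyl imidazolide 25 (not isolated)
Conditions: CDI, THF, rt; then KO2CCH2CO2Me, MgCl2, Et3N, MeCN, rt → 40 °C; aq. citric acid
Reagents that add atoms: potassium methyl malonate COC(=O)CC(=O)[O-].[K+]
Why: decarboxylative Claisen condensation, in which the acyl imidazolide acylates the magnesium enolate of the malonate half ester and loss of CO2 gives the β-keto ester under nearly neutral conditions that spare the silyl and enol ethers.

Step 14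
Reactants: 17 methyl (E)-7-[(tert-butyldimethylsilyl)oxy]-3-methoxy-4-methyl-5-oxodec-2-enoate; 8 1-[2,4,6-tris(benzyloxy)-3,5-bis(bromomethyl)phenyl]butan-1-one
Product: 27 methyl 2-{[2,4,6-tris(benzyloxy)-3-(bromomethyl)-5-butanoylphenyl]methyl}-7-[(tert-butyldimethylsilyl)oxy]-3-methoxy-4-methyl-5-oxodec-3-enoate (stereoisomer mixture)
Conditions: Cs2CO3, DMF, 0 °C → rt; 8 in threefold excess (recovered)
Reagents that add atoms: none
Why: enolate C-alkylation of the vinylogous β-keto ester anion of 17, whose ketone α-carbon C4 already bears a methyl group, so the bulky benzylic bromide should be taken up at the unhindered ester α-carbon C2, as is known for vinylogous β-keto esters substituted at the ketone α-carbon; the excess of 8 keeps the reaction at monoalkylation and the new C2 centre is uncontrolled.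

Step 15
Reactants: 27 monobromide of step 14; 26 rac-methyl (E)-7-[(tert-butyldimethylsilyl)oxy]-5-methoxy-4-methyl-3-oxodec-4-enoate
Product: 28 bis(silyl ether) of the two-armed keto ester, that is 1-[2,4,6-tris(benzyloxy)phenyl]butan-1-one carrying the silyl-protected arm A on C3 and the silyl-protected arm B on C5 (stereoisomer mixture)
Conditions: K2CO3, acetone, rt
Reagents that add atoms: none
Why: classical C-alkylation of a β-keto ester at its doubly activated CH2, the only acidic site of 26 while the arm ketone is masked; the less acidic, hindered CH of 27 should not compete.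

Step 16
Reactants: 28 bis(silyl ether) of the two-armed keto ester
Product: 29 two-armed diol (arm A and arm B each with a free secondary alcohol at the future butyryl carbon; stereoisomer mixture)
Conditions: HF·pyridine, pyridine, THF, 0 °C → rt
Reagents that add atoms: none
Why: fluoride cleavage of two secondary silyl ethers, buffered with pyridine so that the β-hydroxy ketone of arm B does not close onto its methoxy enone.

Step 17
Reactants: 29 two-armed diol
Product: 30 precursor, methyl ester arms A [CH2–CH(CO2CH3)–CO–C(CH3)=C(OCH3)–CH2–CO–C3H7] and B [CH2–CH(CO2CH3)–C(OCH3)=C(CH3)–CO–CH2–CO–C3H7] on C3 and C5 of 1-[2,4,6-tris(benzyloxy)phenyl]butan-1-one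
Conditions: IBX, EtOAc, 70 °C; filtration
Reagents that add atoms: none
Why: 2-iodoxybenzoic acid oxidises secondary alcohols and is a proven reagent for β-hydroxy ketone to 1,3-diketone oxidation; the neutral heterogeneous conditions should leave enol ethers, benzyl ethers and the β-keto ester untouched, and 30 is used without acid contact to avoid 4-pyranone closure of arm B.

Step 18
Reactants: 30 precursor
Product: 32 1-[2,4,6-tris(benzyloxy)-3-[(3-butanoyl-2,6-dihydroxy-4-methoxy-5-methylphenyl)methyl]-5-[(3-butanoyl-2,4-dihydroxy-6-methoxy-5-methylphenyl)methyl]phenyl]butan-1-one, via ring-B-closed monocyclised keto ester 31 (not isolated)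
Conditions: Mg(OMe)2, MeOH/THF, rt → 60 °C; then cold 1 M HCl
Reagents that add atoms: none
Why: Proposed new method: Mg(OMe)2 turns both arms into magnesium-chelated enolates; in arm B the CH2 between the two ketones and in arm A the CH2 between the butyryl carbonyl and the enol ether carbon add to their own methyl ester, expel methoxide, and the resulting cyclohexenediones enolise twice to the phenols, the enol ether carbon becoming the aryl OCH3 carbon (ring B C2–C3, ring A C5–C6). The closest known reaction type is the Claisen (Dieckmann-type) cyclisation of 3,5,7-triketo esters to acylphloroglucinols with Mg(OMe)2, from which this case differs by a methyl enol ether standing in for one ketone and by two closures in one molecule. Both rings close 6-exo-trig across a cis enol ether double bond: arm A has this geometry from lactone 21, and the isomer mixture of arm B should equilibrate through its dienolate. No stereocentre is created, and the two ester α-centres of 30 are lost on aromatisation. The step needs Claisen closure rather than aldol closure onto the butyryl ketone or lactonisation to a pyrone: the ester α-carbon already bears the benzylic substituent, so an aldol adduct would hold a quaternary carbon, cannot aromatise and can revert, methoxide reopens pyrones, and the chelated acylphloroglucinol magnesium salt is the thermodynamic sink.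

Step 19
Reactants: 32 tribenzyl ether of the target
Product: 33 target, CNP0171986.0
Conditions: H2 (1 atm), Pd/C (10%), EtOAc/MeOH, rt
Reagents that add atoms: none
Why: hydrogenolysis of the three aryl benzyl ethers over Pd/C under neutral conditions; the chelated aryl ketones, aryl methyl ethers and diarylmethane bridges should be inert.

Compound list
1 | phloroglucinol | Oc1cc(O)cc(O)c1 | starting material
2 | butyryl chloride | CCCC(Cl)=O | starting material
3 | 1-(2,4,6-trihydroxyphenyl)butan-1-one | CCCC(=O)c1c(O)cc(O)cc1O | intermediate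
4 | 3,5-bis[(dimethyliminio)methyl] derivative of 3, dichloride | CCCC(=O)c1c(O)c(C=[N+](C)C)c(O)c(C=[N+](C)C)c1O.[Cl-].[Cl-] | intermediate (not isolated)
5 | 5-butanoyl-2,4,6-trihydroxybenzene-1,3-dicarbaldehyde | CCCC(=O)c1c(O)c(C=O)c(O)c(C=O)c1O | intermediate
6 | 2,4,6-tris(benzyloxy)-5-butanoylbenzene-1,3-dicarbaldehyde | CCCC(=O)c1c(OCc2ccccc2)c(C=O)c(OCc2ccccc2)c(C=O)c1OCc1ccccc1 | intermediate
7 | 1-[2,4,6-tris(benzyloxy)-3,5-bis(hydroxymethyl)phenyl]butan-1-one | CCCC(=O)c1c(OCc2ccccc2)c(CO)c(OCc2ccccc2)c(CO)c1OCc1ccccc1 | intermediate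
8 | 1-[2,4,6-tris(benzyloxy)-3,5-bis(bromomethyl)phenyl]butan-1-one | CCCC(=O)c1c(OCc2ccccc2)c(CBr)c(OCc2ccccc2)c(CBr)c1OCc1ccccc1 | intermediate
9 | methyl 3-oxopentanoate | CCC(=O)CC(=O)OC | starting material
10 | methyl (E)-3-methoxypent-2-enoate | COC(=O)/C=C(/OC)CC | intermediate
11 | N-methoxy-N-methylacetamide | CC(=O)N(C)OC | starting material
12 | butanal | CCCC=O | starting material
13 | lithium enolate of 11 | C=C([O-])N(C)OC.[Li+] | intermediate (not isolated)
14 | rac-3-hydroxy-N-methoxy-N-methylhexanamide | CCCC(O)CC(=O)N(C)OC | intermediate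
15 | rac-3-[(tert-butyldimethylsilyl)oxy]-N-methoxy-N-methylhexanamide | CCCC(O[Si](C)(C)C(C)(C)C)CC(=O)N(C)OC | intermediate
16 | lithium dienolate of 10 (γ-deprotonated) | CC=C(OC)C=C([O-])OC.[Li+] | intermediate (not isolated)
17 | methyl (E)-7-[(tert-butyldimethylsilyl)oxy]-3-methoxy-4-methyl-5-oxodec-2-enoate, racemic, both diastereomers | COC(=O)/C=C(/OC)C(C)C(=O)CC(O[Si](C)(C)C(C)(C)C)CCC | intermediate
18 | methyl 2-methyl-3-oxobutanoate | COC(=O)C(C)C(C)=O | starting material
19 | methyl (E)-3-methoxy-2-methylbut-2-enoate | COC(=O)/C(C)=C(/OC)C | intermediate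
20 | lithium dienolate of 19 (γ-deprotonated) | C=C(OC)C(C)=C([O-])OC.[Li+] | intermediate (not isolated)
21 | rac-4-methoxy-3-methyl-6-propyl-5,6-dihydro-2H-pyran-2-one | CCCC1CC(OC)=C(C)C(=O)O1 | intermediate
22 | lithium (E)-5-hydroxy-3-methoxy-2-methyloct-2-enoate, racemic | CCCC(O)C/C(OC)=C(/C)C(=O)[O-].[Li+] | intermediate (not isolated)
23 | tert-butyldimethylsilyl (E)-5-[(tert-butyldimethylsilyl)oxy]-3-methoxy-2-methyloct-2-enoate, racemic | CCCC(O[Si](C)(C)C(C)(C)C)C/C(OC)=C(/C)C(=O)O[Si](C)(C)C(C)(C)C | intermediate (not isolated)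
24 | rac-(E)-5-[(tert-butyldimethylsilyl)oxy]-3-methoxy-2-methyloct-2-enoic acid | CCCC(O[Si](C)(C)C(C)(C)C)C/C(OC)=C(/C)C(=O)O | intermediate
25 | acyl imidazolide of 24 | CCCC(O[Si](C)(C)C(C)(C)C)C/C(OC)=C(/C)C(=O)n1ccnc1 | intermediate (not isolated)
26 | rac-methyl (E)-7-[(tert-butyldimethylsilyl)oxy]-5-methoxy-4-methyl-3-oxodec-4-enoate | COC(=O)CC(=O)/C(C)=C(OC)\CC(O[Si](C)(C)C(C)(C)C)CCC | intermediate
27 | methyl 2-{[2,4,6-tris(benzyloxy)-3-(bromomethyl)-5-butanoylphenyl]methyl}-7-[(tert-butyldimethylsilyl)oxy]-3-methoxy-4-methyl-5-oxodec-3-enoate, stereoisomer and E/Z mixture | CCCC(=O)c1c(OCc2ccccc2)c(CBr)c(OCc2ccccc2)c(CC(C(=O)OC)C(OC)=C(C)C(=O)CC(O[Si](C)(C)C(C)(C)C)CCC)c1OCc1ccccc1 | intermediate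
28 | bis(silyl ether): 1-[2,4,6-tris(benzyloxy)phenyl]butan-1-one with silyl-protected arm A on C3 and silyl-protected arm B on C5; arm A enol ether E, arm B E/Z mixture, stereoisomer mixture | CCCC(=O)c1c(OCc2ccccc2)c(CC(C(=O)OC)C(=O)/C(C)=C(OC)\CC(O[Si](C)(C)C(C)(C)C)CCC)c(OCc2ccccc2)c(CC(C(=O)OC)C(OC)=C(C)C(=O)CC(O[Si](C)(C)C(C)(C)C)CCC)c1OCc1ccccc1 | intermediate
29 | two-armed diol (28 with both silyl ethers cleaved), stereoisomer mixture | CCCC(=O)c1c(OCc2ccccc2)c(CC(C(=O)OC)C(=O)/C(C)=C(OC)\CC(O)CCC)c(OCc2ccccc2)c(CC(C(=O)OC)C(OC)=C(C)C(=O)CC(O)CCC)c1OCc1ccccc1 | intermediate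
30 | precursor: 1-[2,4,6-tris(benzyloxy)phenyl]butan-1-one with arm A (methyl 5-methoxy-4-methyl-3,7-dioxodec-4-enoate bonded through C2, enol ether E) on C3 and arm B (methyl 3-methoxy-4-methyl-5,7-dioxodec-3-enoate bonded through C2, E/Z mixture, only the isomer with C2 and C5 cis closes) on C5; two ester α-epimers | CCCC(=O)c1c(OCc2ccccc2)c(CC(C(=O)OC)C(=O)/C(C)=C(OC)\CC(=O)CCC)c(OCc2ccccc2)c(CC(C(=O)OC)C(OC)=C(C)C(=O)CC(=O)CCC)c1OCc1ccccc1 | intermediate
31 | monocyclised keto ester: ring B closed, arm A still open | CCCC(=O)c1c(OCc2ccccc2)c(CC(C(=O)OC)C(=O)/C(C)=C(OC)\CC(=O)CCC)c(OCc2ccccc2)c(Cc2c(O)c(C(=O)CCC)c(O)c(C)c2OC)c1OCc1ccccc1 | intermediate (not isolated)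
32 | tribenzyl ether of the target (central-ring hydroxyls as benzyl ethers) | CCCC(=O)c1c(OCc2ccccc2)c(Cc2c(O)c(C)c(OC)c(C(=O)CCC)c2O)c(OCc2ccccc2)c(Cc2c(O)c(C(=O)CCC)c(O)c(C)c2OC)c1OCc1ccccc1 | intermediate
33 | CNP0171986.0 | CCCC(=O)c1c(O)c(Cc2c(O)c(C)c(OC)c(C(=O)CCC)c2O)c(O)c(Cc2c(O)c(C(=O)CCC)c(O)c(C)c2OC)c1O | target

Total step count: 19. Longest linear sequence: 11 steps (steps 1–5 and 14–19); the two arm fragments take 4 steps each (6–9 and 10–13).

Steps most likely to fail

Step 18. Closure may stop at an aldol or pyrone stage, methoxide may cut the diketone arm by retro-Claisen attack before it closes, or only one arm may close. The fallback uses known chemistry, sets out from 8 and comes back at 32: the outer rings are made as free phenols and joined to the central ring by C-benzylation. Commercial 2-methylphloroglucinol is monomethylated (MeOH, HCl) to 5-methoxy-4-methylbenzene-1,3-diol F1. Friedel–Crafts butyrylation of F1 with 2 and AlCl3 should give both ring-acylated isomers, 1-(2,6-dihydroxy-4-methoxy-3-methylphenyl)butan-1-one F2 and 1-(4,6-dihydroxy-2-methoxy-3-methylphenyl)butan-1-one F3, which are separated. The sodium phenoxide of F2 (NaOMe, MeOH/toluene) is C-benzylated at its only free ring carbon by excess 8 to give 1-[2,4,6-tris(benzyloxy)-3-(bromomethyl)-5-[(3-butanoyl-2,4-dihydroxy-6-methoxy-5-methylphenyl)methyl]phenyl]butan-1-one F4. The phenoxide of F3 then takes the remaining bromide at its free carbon between the two hydroxyls, which gives 32 for step 19.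

Step 14. The ambident anion may be benzylated at the ketone α-carbon C4 or at oxygen, silanol may be eliminated from the β-silyloxy ketone, or both bromides of 8 may react. The fallback sets out from 17 and 8 and comes back at 27. Compound 17 is converted with Me3SiOTf and Et3N into its silyl dienol ether, methyl 7-[(tert-butyldimethylsilyl)oxy]-3-methoxy-4-methyl-5-[(trimethylsilyl)oxy]deca-2,4-dienoate F5. This neutral 1,3-dioxygenated diene is alkylated by 8 (threefold excess) under ZnBr2 catalysis in CH2Cl2 at −40 °C. Lewis-acid alkylations of silyl dienol ethers by ionisable benzylic halides take place at the diene terminus (vinylogous Mukaiyama regiochemistry), here C2, and should give 27 without a basic enolate.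

Step 3. Etherification may stall at partly benzylated, still chelated phenols, or benzylation at a ring carbon may break aromaticity. The fallback sets out from 3 and comes back at 6: the ethers are made before the aldehydes. Compound 3 is benzylated (BnBr, K2CO3, DMF) to 1-[2,4,6-tris(benzyloxy)phenyl]butan-1-one F6, whose phenols are flanked by one carbonyl at most. The two remaining ring positions are then formylated by Rieche formylation (Cl2CHOMe, SnCl4, CH2Cl2, −78 → 0 °C, then water), which gives 6 for step 4.

Further compounds
F1 | step 18 | 5-methoxy-4-methylbenzene-1,3-diol | COc1cc(O)cc(O)c1C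
F2 | step 18 | 1-(2,6-dihydroxy-4-methoxy-3-methylphenyl)butan-1-one | CCCC(=O)c1c(O)cc(OC)c(C)c1O
F3 | step 18 | 1-(4,6-dihydroxy-2-methoxy-3-methylphenyl)butan-1-one | CCCC(=O)c1c(O)cc(O)c(C)c1OC
F4 | step 18 | 1-[2,4,6-tris(benzyloxy)-3-(bromomethyl)-5-[(3-butanoyl-2,4-dihydroxy-6-methoxy-5-methylphenyl)methyl]phenyl]butan-1-one | CCCC(=O)c1c(OCc2ccccc2)c(CBr)c(OCc2ccccc2)c(Cc2c(O)c(C(=O)CCC)c(O)c(C)c2OC)c1OCc1ccccc1
F5 | step 14 | methyl 7-[(tert-butyldimethylsilyl)oxy]-3-methoxy-4-methyl-5-[(trimethylsilyl)oxy]deca-2,4-dienoate | COC(=O)C=C(OC)C(C)=C(O[Si](C)(C)C)CC(O[Si](C)(C)C(C)(C)C)CCC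
F6 | step 3 | 1-[2,4,6-tris(benzyloxy)phenyl]butan-1-one | CCCC(=O)c1c(OCc2ccccc2)cc(OCc2ccccc2)cc1OCc1ccccc1
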